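**Plan**

- Cuts: C8–C17 (the formyl carbon, from a Δ7 enol triflate of a C8 ketone), C9–C11 (the side chain, by Negishi coupling of a Δ8 enol triflate of a C9 ketone), then ring A at C2–C3, C4–C5 and C1–C10 in a single operation.
- Enabling feature: C10 is a methyl-bearing quaternary carbon between C5 and C9. With C9 as a ketone, C9(=O)–C10(CH3)=C5 is the enone of carvone (ring B), electrophilic at C5 and nucleophilic at C10 after the addition. The C3–C4 unit with its two methyls is isobutyronitrile (nucleophilic at C4, electrophilic at C3), and C1–C2 is phenyl vinyl sulfone.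
- Forward: ring B is (S)-carvone; a Michael–Michael–Thorpe cascade closes ring A on it. The helpers (C7 isopropenyl, C2 sulfonyl, C9 ketone) are then removed or used: dealkenylation, desulfonylation with C3 reduction, Negishi coupling at C9, hydroboration to move oxygen to C8, Δ7 enol triflate, formylation.
- Stereochemistry: the C7 isopropenyl group of (S)-carvone sets C5 (trans addition) and C5 sets C10 (anti alkylation, hence the trans ring fusion). C3 comes from axial hydride attack, C9 from hydroboration anti to the C10 methyl, C13 from methyl hydrogen (R)-3-methylglutarate.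

Key step: step 1

Remark: labdane numbering of the target is used for every bicyclic compound (ring A = C1–C5 and C10, ring B = C5–C10, C17 = formyl carbon, C20 = methyl on C10); "trans" always means H5 anti to the C10 methyl, and the ring system has the absolute configuration of the target throughout.

**Route**

Step 1
Reactants: 1 (S)-(+)-carvone; 2 isobutyronitrile; 3 phenyl vinyl sulfone
Product: 8 2-(phenylsulfonyl)-7-(prop-1-en-2-yl)-4,4,10-trimethyl-trans-decalin-3,9-dione (C2 epimers), via lithiated nitrile 4 (not isolated), via lithium enolate 5 (not isolated), via lithiated sulfone 6 (not isolated), via enamino sulfone 7 (not isolated)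
Conditions: LiN(iPr)2, 2, THF, −78 °C; 1, THF/DMPU, −78 to −30 °C; 3, −78 to 0 °C; then 2 M aq. HCl, THF, 25 °C
Reagents that add atoms: water, O
Why: The lithiated nitrile adds 1,4 to the C9(=O)–C10=C5 enone of 1 (bond C4–C5), the C9/C10 enolate so formed adds to 3 (bond C1–C10), and the resulting α-sulfonyl carbanion attacks the nitrile carbon (bond C2–C3), the primary enamine being hydrolysed to the C3 ketone by the acid. The closest known reaction type is the Michael–Michael–ring-closure (MIMIRC) three-component annulation of an enolate with two acceptors, ended here by a Thorpe–Ziegler addition of a carbanion to a nitrile. Ring A closes by 6-exo-dig attack of C2 on the C3 nitrile between two arms that are trans and diequatorial on ring B, which should give the trans ring fusion. C5 is set by axial attack anti to the C7 isopropenyl group of 1, and C10 by approach of 3 to the tetrasubstituted enolate anti to the bulky cyanoisopropyl group on C5, which leaves the methyl syn to C4. The step needs 1,4- over 1,2-addition (the 1,2-adduct of the fully substituted nitrile anion is hindered and reverts, helped by DMPU), C- over O-alkylation (soft vinyl sulfone) and ring closure faster than proton transfer from C8 (intramolecular attack on an unhindered nitrile at low temperature).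

Step 2
Reactants: 8 keto sulfone
Product: 10 2-(phenylsulfonyl)-4,4,10-trimethyl-trans-decalin-3,9-dione (C2 epimers), via methoxy hydroperoxide 9 (not isolated)
Conditions: O3, CH2Cl2/MeOH, −78 °C; then FeSO4·7H2O, PhSH, −78 to 25 °C
Reagents that add atoms: none
Why: Ozone should cleave only the electron-rich 1,1-disubstituted alkene (the keto sulfone is hardly enolized) to the α-methoxy hydroperoxide, which divalent iron reduces to an alkoxy radical that loses methyl acetate by β-scission, the C7 radical then taking hydrogen from the thiol (dealkenylative hydrogenation), so that the stereocontrol element is removed and C7 becomes CH2.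

Step 3
Reactants: 10 dealkenylated keto sulfone
Product: 12 4,4,10-trimethyl-3-oxo-2-(phenylsulfonyl)-trans-Δ8-octalin-9-yl trifluoromethanesulfonate, via dipotassium dianion 11 (not isolated)
Conditions: KN(SiMe3)2 (2.1 equiv), THF, −78 °C; PhNTf2 (1.0 equiv), −78 to 0 °C; aq. NH4Cl
Reagents that add atoms: N-phenylbis(trifluoromethanesulfonimide), O=S(=O)(N(c1ccccc1)S(=O)(=O)C(F)(F)F)C(F)(F)F
Why: The first equivalent of base is taken up by the acidic C2–H between sulfone and ketone, the second makes the only possible enolate of the C9 ketone (towards C8, C10 being quaternary), and this far more nucleophilic enolate oxygen alone should be sulfonylated (enol triflate formation under dianion control).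

Step 4
Reactants: 12 enol triflate keto sulfone
Product: 14 3-hydroxy-4,4,10-trimethyl-trans-Δ8-octalin-9-yl trifluoromethanesulfonate (3-OH equatorial and syn to the C10 methyl), via ketone 13 (not isolated)
Conditions: SmI2 (2.2 equiv), THF/MeOH, −78 °C; then NaBH4, −78 to 0 °C
Reagents that add atoms: none
Why: Samarium diiodide cleaves the C2–S bond of the α-sulfonyl ketone (reductive desulfonylation, the samarium enolate being protonated by methanol) and leaves the enol triflate alone, and borohydride then adds to the C3 ketone along the axial trajectory, as is usual for 4,4-dimethyl-3-oxo decalins, to give the equatorial alcohol.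

Step 5
Reactants: 14 hydroxy enol triflate
Product: 15 3-(tert-butyldimethylsilyloxy)-4,4,10-trimethyl-trans-Δ8-octalin-9-yl trifluoromethanesulfonate
Conditions: tBuMe2SiOTf, 2,6-lutidine, CH2Cl2, 0 °C
Reagents that add atoms: tert-butyldimethylsilyl trifluoromethanesulfonate, CC(C)(C)[Si](C)(C)OS(=O)(=O)C(F)(F)F
Why: The silyl triflate with a hindered pyridine base silylates even this neopentyl-type secondary alcohol (silyl ether protection), so that the C3 oxygen survives the later oxidation and enolate steps.

Step 6
Reactants: 16 methyl hydrogen (R)-3-methylglutarate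
Product: 17 methyl (R)-5-hydroxy-3-methylpentanoate
Conditions: BH3·SMe2, THF, 0 to 25 °C; MeOH quench
Reagents that add atoms: none
Why: Borane reduces a free carboxylic acid much faster than a methyl ester (chemoselective acid reduction), and the C13 stereocenter is not touched.

Step 7
Reactants: 17 hydroxy ester
Product: 18 methyl (S)-5-iodo-3-methylpentanoate (same spatial arrangement; the descriptor changes with the priorities)
Conditions: I2, PPh3, imidazole, CH2Cl2, 0 to 25 °C
Reagents that add atoms: iodine, II
Why: Appel-type iodination of the primary alcohol proceeds under neutral conditions by SN2 displacement of the oxyphosphonium group and does not affect the ester or C13.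

Step 8
Reactants: 15 silyl-protected enol triflate; 18 iodo ester
Product: 20 methyl (13R)-3-(tert-butyldimethylsilyloxy)-17-norlabd-8-en-15-oate, via zinc reagent 19 (not isolated)
Conditions: 18, Zn dust, LiCl, THF, 40 °C; then 15, PdCl2(dppf) (5 mol %), THF/DMA, 50 °C
Reagents that add atoms: none
Why: Zinc inserts into the primary C–I bond without attacking the ester, and the alkylzinc iodide couples with the hindered enol triflate under palladium catalysis (Negishi coupling) to form the C9–C11 bond.

Step 9
Reactants: 20 Δ8 alkene
Product: 22 methyl (13R)-3-(tert-butyldimethylsilyloxy)-8-hydroxy-17-norlabdan-15-oate (H9 and 8-OH anti to the C10 methyl), via alkylborane 21 (not isolated)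
Conditions: BH3·SMe2, THF, 0 to 25 °C; then NaBO3·4H2O, H2O, 25 °C
Reagents that add atoms: sodium perborate, [Na+].[O-]OB=O
Why: Borane adds syn to the trisubstituted Δ8 alkene with boron on the less substituted C8 and from the face anti to the axial C10 methyl, which sets H9 anti to that methyl (side chain equatorial), and perborate replaces boron by OH with retention without hydrolysing the methyl ester (hydroboration–oxidation).

Step 10
Reactants: 22 C8 alcohol
Product: 23 methyl (13R)-3-(tert-butyldimethylsilyloxy)-8-oxo-17-norlabdan-15-oate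
Conditions: Dess–Martin periodinane, CH2Cl2, 25 °C
Reagents that add atoms: none
Why: Dess–Martin oxidation converts the secondary C8 alcohol into the ketone under conditions that leave the silyl ether and the ester intact, and the C9 configuration next to the new ketone is the thermodynamic one.

Step 11
Reactants: 23 C8 ketone
Product: 25 methyl (13R)-3-(tert-butyldimethylsilyloxy)-8-(trifluoromethylsulfonyloxy)-17-norlabd-7-en-15-oate, via potassium enolate 24 (not isolated)
Conditions: KN(SiMe3)2 (1.05 equiv), THF, −78 °C; PhNTf2, −78 °C; aq. NH4Cl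
Reagents that add atoms: N-phenylbis(trifluoromethanesulfonimide), O=S(=O)(N(c1ccccc1)S(=O)(=O)C(F)(F)F)C(F)(F)F
Why: The hindered amide base removes the accessible C7 proton of the C8 ketone in preference to the shielded tertiary C9–H and to the less acidic ester α-protons, and the kinetic enolate is trapped on oxygen (enol triflate formation), which places the double bond at C7–C8.

Step 12
Reactants: 25 Δ7 enol triflate
Product: 26 methyl (13R)-3-(tert-butyldimethylsilyloxy)-17-oxolabd-7-en-15-oate
Conditions: Pd(PPh3)4 (5 mol %), CO (3 atm), Bu3SnH (slow addition), LiCl, THF, 50 °C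
Reagents that add atoms: carbon monoxide, [C-]#[O+]
Why: Zerovalent palladium inserts into the C8–O bond of the enol triflate, CO insertion gives the acyl palladium species and tin hydride delivers hydride to it (palladium-catalysed reductive carbonylation, a formylation), so that the enal forms directly and the saturated methyl ester is not involved.

Step 13
Reactants: 26 silyl-protected enal
Product: 27 methyl (3R,5S,9S,10R,13R)-3-hydroxy-17-oxolabd-7-en-15-oate (CNP0285000.1)
Conditions: 48% aq. HF, MeCN, 25 °C
Reagents that add atoms: none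
Why: Fluoride cleaves the silicon–oxygen bond (desilylation) under mildly acidic conditions that are harmless to the enal and the methyl ester.

**Compound list**

1 | (S)-(+)-carvone | CC1=CC[C@@H](CC1=O)C(C)=C | starting material
2 | isobutyronitrile | CC(C)C#N | starting material
3 | phenyl vinyl sulfone | C=CS(=O)(=O)c1ccccc1 | starting material
4 | 2-lithio-2-methylpropanenitrile | [Li]C(C)(C)C#N | intermediate
5 | lithium enolate of the 1,4-adduct (cyanoisopropyl on C5 trans to the C7 isopropenyl) | [Li+].[O-]C1=C(C)[C@@H](C(C)(C)C#N)C[C@H](C(C)=C)C1 | intermediate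
6 | lithiated sulfone (sulfonylethyl arm on C10 anti to the C5 substituent) | [Li+].O=C1C[C@@H](C(C)=C)C[C@H](C(C)(C)C#N)[C@@]1(C)C[CH-]S(=O)(=O)c1ccccc1 | intermediate
7 | 3-amino-2-(phenylsulfonyl)-7-(prop-1-en-2-yl)-4,4,10-trimethyl-trans-Δ2-octalin-9-one | O=C1C[C@@H](C(C)=C)C[C@@H]2C(C)(C)C(N)=C(S(=O)(=O)c3ccccc3)C[C@@]12C | intermediate
8 | 2-(phenylsulfonyl)-7-(prop-1-en-2-yl)-4,4,10-trimethyl-trans-decalin-3,9-dione (C2 epimers; isopropenyl syn to H5) | O=C1C[C@@H](C(C)=C)C[C@@H]2C(C)(C)C(=O)C(S(=O)(=O)c3ccccc3)C[C@@]12C | intermediate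
9 | 7-(1-hydroperoxy-1-methoxyethyl) analogue of 8 | O=C1C[C@@H](C(C)(OC)OO)C[C@@H]2C(C)(C)C(=O)C(S(=O)(=O)c3ccccc3)C[C@@]12C | intermediate
10 | 2-(phenylsulfonyl)-4,4,10-trimethyl-trans-decalin-3,9-dione (C2 epimers) | O=C1CCC[C@@H]2C(C)(C)C(=O)C(S(=O)(=O)c3ccccc3)C[C@@]12C | intermediate
11 | dipotassium dianion of 10 (C2/C3 sulfonyl enolate and C8/C9 enolate) | [K+].[K+].[O-]C1=CCC[C@@H]2C(C)(C)C([O-])=C(S(=O)(=O)c3ccccc3)C[C@@]12C | intermediate
12 | 4,4,10-trimethyl-3-oxo-2-(phenylsulfonyl)-trans-Δ8-octalin-9-yl trifluoromethanesulfonate | FC(F)(F)S(=O)(=O)OC1=CCC[C@@H]2C(C)(C)C(=O)C(S(=O)(=O)c3ccccc3)C[C@@]12C | intermediate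
13 | 4,4,10-trimethyl-3-oxo-trans-Δ8-octalin-9-yl trifluoromethanesulfonate | FC(F)(F)S(=O)(=O)OC1=CCC[C@@H]2C(C)(C)C(=O)CC[C@@]12C | intermediate
14 | 3-hydroxy-4,4,10-trimethyl-trans-Δ8-octalin-9-yl trifluoromethanesulfonate (3-OH equatorial, syn to the C10 methyl) | FC(F)(F)S(=O)(=O)OC1=CCC[C@@H]2C(C)(C)[C@H](O)CC[C@@]12C | intermediate
15 | tert-butyldimethylsilyl ether of 14 | FC(F)(F)S(=O)(=O)OC1=CCC[C@@H]2C(C)(C)[C@H](O[Si](C)(C)C(C)(C)C)CC[C@@]12C | intermediate
16 | methyl hydrogen (R)-3-methylglutarate | COC(=O)C[C@H](C)CC(=O)O | starting material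
17 | methyl (R)-5-hydroxy-3-methylpentanoate | COC(=O)C[C@H](C)CCO | intermediate
18 | methyl (S)-5-iodo-3-methylpentanoate | COC(=O)C[C@H](C)CCI | intermediate
19 | [(S)-5-methoxy-3-methyl-5-oxopentyl]zinc iodide | COC(=O)C[C@H](C)CC[Zn]I | intermediate
20 | methyl (13R)-3-(tert-butyldimethylsilyloxy)-17-norlabd-8-en-15-oate | COC(=O)C[C@H](C)CCC1=CCC[C@@H]2C(C)(C)[C@H](O[Si](C)(C)C(C)(C)C)CC[C@@]12C | intermediate
21 | C8 alkylborane from 20 (boron and H9 anti to the C10 methyl) | COC(=O)C[C@H](C)CC[C@@H]1[C@@H](B)CC[C@@H]2C(C)(C)[C@H](O[Si](C)(C)C(C)(C)C)CC[C@@]12C | intermediate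
22 | methyl (13R)-3-(tert-butyldimethylsilyloxy)-8-hydroxy-17-norlabdan-15-oate | COC(=O)C[C@H](C)CC[C@@H]1[C@@H](O)CC[C@@H]2C(C)(C)[C@H](O[Si](C)(C)C(C)(C)C)CC[C@@]12C | intermediate
23 | methyl (13R)-3-(tert-butyldimethylsilyloxy)-8-oxo-17-norlabdan-15-oate | COC(=O)C[C@H](C)CC[C@@H]1C(=O)CC[C@@H]2C(C)(C)[C@H](O[Si](C)(C)C(C)(C)C)CC[C@@]12C | intermediate
24 | potassium Δ7 enolate of 23 | [K+].COC(=O)C[C@H](C)CC[C@@H]1C([O-])=CC[C@@H]2C(C)(C)[C@H](O[Si](C)(C)C(C)(C)C)CC[C@@]12C | intermediate
25 | methyl (13R)-3-(tert-butyldimethylsilyloxy)-8-(trifluoromethylsulfonyloxy)-17-norlabd-7-en-15-oate | COC(=O)C[C@H](C)CC[C@@H]1C(OS(=O)(=O)C(F)(F)F)=CC[C@@H]2C(C)(C)[C@H](O[Si](C)(C)C(C)(C)C)CC[C@@]12C | intermediate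
26 | methyl (13R)-3-(tert-butyldimethylsilyloxy)-17-oxolabd-7-en-15-oate | COC(=O)C[C@H](C)CC[C@@H]1C(C=O)=CC[C@@H]2C(C)(C)[C@H](O[Si](C)(C)C(C)(C)C)CC[C@@]12C | intermediate
27 | methyl (3R,5S,9S,10R,13R)-3-hydroxy-17-oxolabd-7-en-15-oate | COC(=O)C[C@H](C)CC[C@@H]1C(C=O)=CC[C@@H]2C(C)(C)[C@H](O)CC[C@@]12C | target

**Step count and risks**

Total step count: 13. Longest linear sequence: 11 (steps 1–5 and 8–13).

Steps most likely to fail:

1. Step 1. The cascade may stall or divert through 1,2-addition to or enolization of the enone, through proton transfer from C8 to the α-sulfonyl carbanion before ring closure (open-chain or bridged products), or through oligomerization of the vinyl sulfone. Fallback, from 1 back to 8: the anion 4 is added to 1 as before but the enolate is trapped with chlorotrimethylsilane, which gives the isolable trimethylsilyl enol ether F1. Methyllithium sets free the lithium enolate 5, which adds to 3 (via 6) and is quenched to the isolated keto nitrile sulfone F2. F2 is then cyclised in a separate flask with LiN(iPr)2 (2.2 equiv, THF, −78 to 0 °C) through the dilithium dianion F3, in which the C9 ketone is parked as its C8 enolate and only the sulfonyl carbanion closes onto the nitrile to give 7. Aqueous HCl hydrolyses 7 and the route is rejoined at 8.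

2. Step 3. Site selectivity may be lost, with sulfonylation at the oxygen of the sulfone-stabilised enolate or at both enolates. Fallback, from 10 back to 12: tBuMe2SiOTf/Et3N silylates only the acidic keto sulfone and masks C3 as the silyl enol ether F4. Tf2O with 2,6-di-tert-butyl-4-methylpyridine in CH2Cl2 then converts the single free ketone into the enol triflate F5 without an enolate. Aqueous HF in MeCN cleaves the silyl enol ether and returns 12.

3. Step 9. Hydroboration of the hindered trisubstituted alkene may be slow, so that the excess borane reduces the methyl ester, or the facial selectivity may be poor. Fallback, from 20 back to 23: mCPBA epoxidises the alkene anti to the C10 methyl to give the epoxide F6. BF3·OEt2 opens it at C9 with a 1,2-hydride shift from C8 (Meinwald rearrangement) to the C9-epimeric ketone F7. DBU in CH2Cl2 equilibrates C9 to the equatorial side chain and gives 23, so that step 10 is not needed.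

Further compounds
F1 | step 1 | trimethylsilyl enol ether of the 1,4-adduct of 4 and 1 | C[Si](C)(C)OC1=C(C)[C@@H](C(C)(C)C#N)C[C@H](C(C)=C)C1
F2 | step 1 | keto nitrile sulfone (protonated form of 6) | O=C1C[C@@H](C(C)=C)C[C@H](C(C)(C)C#N)[C@@]1(C)CCS(=O)(=O)c1ccccc1
F3 | step 1 | dilithium dianion of F2 (C8/C9 enolate and α-sulfonyl carbanion) | [Li+].[Li+].[O-]C1=C[C@@H](C(C)=C)C[C@H](C(C)(C)C#N)[C@@]1(C)C[CH-]S(=O)(=O)c1ccccc1
F4 | step 3 | C3 tert-butyldimethylsilyl enol ether of 10 | O=C1CCC[C@@H]2C(C)(C)C(O[Si](C)(C)C(C)(C)C)=C(S(=O)(=O)c3ccccc3)C[C@@]12C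
F5 | step 3 | Δ8 enol triflate of F4 | FC(F)(F)S(=O)(=O)OC1=CCC[C@@H]2C(C)(C)C(O[Si](C)(C)C(C)(C)C)=C(S(=O)(=O)c3ccccc3)C[C@@]12C
F6 | step 9 | 8,9-epoxide of 20 (oxygen anti to the C10 methyl) | COC(=O)C[C@H](C)CC[C@]12O[C@H]1CC[C@@H]1C(C)(C)[C@H](O[Si](C)(C)C(C)(C)C)CC[C@@]21C
F7 | step 9 | C9 epimer of 23 | COC(=O)C[C@H](C)CC[C@H]1C(=O)CC[C@@H]2C(C)(C)[C@H](O[Si](C)(C)C(C)(C)C)CC[C@@]12C
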